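**Plan** (eremophilane numbering: ring A = C1–C5, C10; ring B = C5–C10; ester on C3, methyls on C4 and C5, ketone C8, hydroxyl C9, alkene C7=C11, CH2OH = C12)
- Retrosynthesis: the Z unit C8(=O)–C7=C11(CH3)–C12H2OH is unmasked from a 3-methylfuran whose oxygen bridges C8 and C12, and C9–OH from C9–B; the C3–O acyl bond is cut; then C8–C9 and C5–C10 are cut together; the open chain is cut at furyl–C6, C9=C10 and C3–C4.
- Enabling feature: with the furan in place, furan C8=C7 plus a C6=C5 alkene form a 1-oxy-diene and C9=C10 an alkenylboronate, so one intramolecular [4+2] event closes ring B by both bonds and ring A by C5–C10 from an acyclic precursor.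
- Forward order: C3/C4 stereodiad, Z-iodoalkene, alkenylboronate, furan coupling, cycloaddition (rings A and B at once), acylation with the separately made trienoic acid, C–B oxidation, furan oxidation, aldehyde reduction.
- Stereochemistry: C4 from (R)-but-3-yn-2-ol, C3 by a syn-selective SE2' addition; C5, C10 and C9 in the cycloaddition (Z diene gives the cis fusion, E dienophile fixes C9, C4 directs the face); Z-C7=C11 from the furan ring; triene geometry from syn-carboalumination and a Heck reaction.

Key step: step 8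

Remark on the chemistry: compounds 1, 4, 8, 10, 18 and 22 are taken as commercial; the target is handled as the open hydroxy enone, which can lose water to the furan under acid, so the last step and its work-up are kept neutral.

**Step 1**
Reactants: 1 (R)-but-3-yn-2-ol
Product: 2 (R)-but-3-yn-2-yl methanesulfonate
Conditions: MsCl, Et3N, CH2Cl2, −78 → 0 °C
Reagents that add atoms: methanesulfonyl chloride, CS(=O)(=O)Cl
Why: O-sulfonylation leaves the stereocentre untouched and installs the leaving group for the SN2' step.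

**Step 2**
Reactants: 2 (R)-but-3-yn-2-yl methanesulfonate
Product: 3 (P)-tributyl(buta-1,2-dien-1-yl)stannane
Conditions: Bu3SnH, LiN(iPr)2, THF, 0 °C; CuBr·SMe2, −78 °C; then 2, −78 °C
Reagents that add atoms: tributyltin hydride, CCCC[SnH](CCCC)CCCC
Why: anti SN2' displacement of the propargylic mesylate by a stannylcuprate should transfer the central chirality of 2 to the axial chirality of the allene.

**Step 3**
Reactants: 3 (P)-tributyl(buta-1,2-dien-1-yl)stannane; 4 pent-4-enal
Product: 5 (3R,4R)-3-methyloct-7-en-1-yn-4-ol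
Conditions: BF3·OEt2, CH2Cl2, −78 °C
Reagents that add atoms: none
Why: BF3-promoted SE2' propargylation through an open transition state, in which attack anti to tin fixes the methyl-bearing carbon (future C4, R) and the synclinal approach of the aldehyde gives the syn carbinol (future C3, R).

**Step 4**
Reactants: 5 (3R,4R)-3-methyloct-7-en-1-yn-4-ol
Product: 7 (1Z,3R,4R)-1-iodo-2,3-dimethylocta-1,7-dien-4-ol, via cyclic alkenylalane chelate 6 (not isolated)
Conditions: Me3Al (4 equiv), Cp2ZrCl2 (0.25 equiv), ClCH2CH2Cl, 23 °C then reflux; I2, THF, −30 → 0 °C; aq. K2CO3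
Reagents that add atoms: trimethylaluminium, C[Al](C)C; iodine, II
Why: Negishi carboalumination puts methyl on the internal alkyne carbon, heating should isomerise the alkenylalane to the six-membered aluminium alkoxide chelate (anti-carbometalation of a homopropargylic alcohol), and iodinolysis with retention gives iodine cis to the carbinol chain, the monosubstituted alkene being far less reactive.

**Step 5**
Reactants: 7 (1Z,3R,4R)-1-iodo-2,3-dimethylocta-1,7-dien-4-ol; 8 vinylboronic acid pinacol ester
Product: 9 (1Z,3R,4R,7E)-1-iodo-2,3-dimethyl-8-(4,4,5,5-tetramethyl-1,3,2-dioxaborolan-2-yl)octa-1,7-dien-4-ol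
Conditions: second-generation Grubbs catalyst (5 mol %), 8 (3 equiv), CH2Cl2, 40 °C
Reagents that add atoms: none
Why: olefin cross-metathesis of the terminal alkene with the vinylboronate is E-selective on steric grounds, and the trisubstituted iodoalkene should not engage the ruthenium carbene.

**Step 6**
Reactants: 10 3,4-dibromofuran
Product: 12 3-bromo-4-methylfuran, via (4-bromofuran-3-yl)lithium 11 (not isolated)
Conditions: n-BuLi (1.0 equiv), Et2O, −78 °C; MeI, −78 → 0 °C
Reagents that add atoms: iodomethane, CI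
Why: a single bromine–lithium exchange followed by methylation of the 3-furyllithium, kept cold so that lithium does not migrate to C2.

**Step 7**
Reactants: 12 3-bromo-4-methylfuran; 9 (1Z,3R,4R,7E)-1-iodo-2,3-dimethyl-8-(4,4,5,5-tetramethyl-1,3,2-dioxaborolan-2-yl)octa-1,7-dien-4-ol
Product: 15 (1Z,3R,4R,7E)-2,3-dimethyl-1-(4-methylfuran-3-yl)-8-(4,4,5,5-tetramethyl-1,3,2-dioxaborolan-2-yl)octa-1,7-dien-4-ol, via (4-methylfuran-3-yl)lithium 13 (not isolated), via (4-methylfuran-3-yl)zinc chloride 14 (not isolated)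
Conditions: 12 (2.5 equiv), n-BuLi, THF, −78 °C; ZnCl2, −78 → 0 °C; then 9, Pd(PPh3)4 (5 mol %), THF, 23–40 °C
Reagents that add atoms: none
Why: Negishi coupling should retain the Z geometry of the iodoalkene, the pinacol boronate is not transmetalated without base, and the excess organozinc absorbs the free hydroxyl.

**Step 8**
Reactants: 15 (1Z,3R,4R,7E)-2,3-dimethyl-1-(4-methylfuran-3-yl)-8-(4,4,5,5-tetramethyl-1,3,2-dioxaborolan-2-yl)octa-1,7-dien-4-ol
Product: 17 (4aS,5R,6R,8aR,9R)-3,4a,5-trimethyl-9-(4,4,5,5-tetramethyl-1,3,2-dioxaborolan-2-yl)-4,4a,5,6,7,8,8a,9-octahydronaphtho[2,3-b]furan-6-ol, via dihydrobenzofuran cycloadduct 16 (not isolated)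
Conditions: 1,2-dichlorobenzene (0.01 M), BHT (10 mol %), argon, sealed tube, 190 °C; then PPTS (5 mol %), CH2Cl2, 23 °C
Reagents that add atoms: none
Why: On heating, the furan C8=C7 bond and the (Z)-C6=C5 alkene should react as one electron-rich 1-oxy-diene with the (E)-alkenylboronate C9=C10 in a concerted, asynchronous intramolecular [4+2] cycloaddition that forms C5–C10 and C8–C9, after which cycloadduct 16 rearomatises by acid-mediated 1,3-hydrogen shift from C8 to C6. The closest known reaction types are the intramolecular Diels–Alder reaction of 3-vinylfurans in the extra-annular mode and Diels–Alder reactions of alkenylboronic esters as masked enol dienophiles. Ring B is closed by both new bonds as the six-membered cycloadduct ring, and ring A is closed at the same time by the C5–C10 bond across the four-carbon tether C4–C3–C2–C1 (a 1,3,9-decatriene closure to a decalin). At C5 and C10 the Z diene geometry puts the tether on the inside position of C5, so only the cis-fused transition state is reachable and H-10 ends up cis to the C5 methyl; at C9 the E dienophile geometry is transferred suprafacially, so boron ends up cis to H-10. The absolute sense at C5, C10 and C9 is dictated by C4: allylic 1,3-strain turns H-4 toward the furan C8–H, the tether folds as a chair with the C4 methyl and the C3 hydroxyl both equatorial, and the dienophile adds to the diene face anti to the C4 methyl. The step needs periselectivity (vinylfuran diene, not the furan ring), regiochemistry and exo-tether/endo-boron selectivity, all enforced by the short tether on a Z diene, plus the π-facial selectivity secured by C4.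

**Step 9**
Reactants: 18 (E)-oct-2-enal
Product: 19 (E)-non-3-en-1-yne
Conditions: Me3SiCHN2, LiN(iPr)2, THF, −78 → 23 °C; then H2O
Reagents that add atoms: (trimethylsilyl)diazomethane, C[Si](C)(C)C=[N+]=[N-]
Why: Colvin homologation (1,2-addition, Peterson-type loss of silanolate, 1,2-hydrogen shift of the alkylidene carbene) should give the enyne without touching the E alkene.

**Step 10**
Reactants: 19 (E)-non-3-en-1-yne
Product: 21 (1E,3E)-1-iodo-2-methylnona-1,3-diene, via dienyldimethylalane 20 (not isolated)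
Conditions: Me3Al (2 equiv), Cp2ZrCl2 (0.2 equiv), CH2Cl2, 0 → 23 °C; I2, THF, −30 °C; aq. K2CO3
Reagents that add atoms: trimethylaluminium, C[Al](C)C; iodine, II
Why: Negishi carboalumination adds methyl and aluminium syn with methyl on the internal carbon, and iodinolysis with retention gives the (1E,3E)-dienyl iodide.

**Step 11**
Reactants: 21 (1E,3E)-1-iodo-2-methylnona-1,3-diene; 22 acrylic acid
Product: 23 (2E,4E,6E)-5-methyldodeca-2,4,6-trienoic acid
Conditions: Pd(OAc)2 (5 mol %), K2CO3 (2.5 equiv), Bu4NCl, DMF, 23–50 °C; then aq. HCl to pH 3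
Reagents that add atoms: none
Why: Heck reaction under ligand-free phase-transfer conditions, with retention at the dienyl iodide and syn-insertion/syn-β-hydride elimination giving the new 2E alkene.

**Step 12**
Reactants: 17 (4aS,5R,6R,8aR,9R)-3,4a,5-trimethyl-9-(4,4,5,5-tetramethyl-1,3,2-dioxaborolan-2-yl)-4,4a,5,6,7,8,8a,9-octahydronaphtho[2,3-b]furan-6-ol; 23 (2E,4E,6E)-5-methyldodeca-2,4,6-trienoic acid
Product: 24 (4aS,5R,6R,8aR,9R)-3,4a,5-trimethyl-9-(4,4,5,5-tetramethyl-1,3,2-dioxaborolan-2-yl)-4,4a,5,6,7,8,8a,9-octahydronaphtho[2,3-b]furan-6-yl (2E,4E,6E)-5-methyldodeca-2,4,6-trienoate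
Conditions: EDC·HCl (2 equiv), DMAP (1 equiv), CH2Cl2, 0 → 23 °C
Reagents that add atoms: none
Why: Steglich esterification of the only free hydroxyl (C3–OH); the C9 oxygen is still masked as a carbon–boron bond, so no protecting group is needed.

**Step 13**
Reactants: 24 (4aS,5R,6R,8aR,9R)-3,4a,5-trimethyl-9-(4,4,5,5-tetramethyl-1,3,2-dioxaborolan-2-yl)-4,4a,5,6,7,8,8a,9-octahydronaphtho[2,3-b]furan-6-yl (2E,4E,6E)-5-methyldodeca-2,4,6-trienoate
Product: 25 (4aR,5R,6R,8aS,9R)-9-hydroxy-3,4a,5-trimethyl-4,4a,5,6,7,8,8a,9-octahydronaphtho[2,3-b]furan-6-yl (2E,4E,6E)-5-methyldodeca-2,4,6-trienoate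
Conditions: NaBO3·4H2O (5 equiv), THF/H2O (1:1), 23 °C
Reagents that add atoms: sodium perborate tetrahydrate, [Na+].[O-]OB=O
Why: perborate oxidation of the secondary alkylboronate, in which C9 migrates from boron to oxygen with retention, should give the C9 alcohol cis to H-10 under mildly basic conditions that spare ester, triene and furan.

**Step 14**
Reactants: 25 (4aR,5R,6R,8aS,9R)-9-hydroxy-3,4a,5-trimethyl-4,4a,5,6,7,8,8a,9-octahydronaphtho[2,3-b]furan-6-yl (2E,4E,6E)-5-methyldodeca-2,4,6-trienoate
Product: 27 (1R,2R,4aS,5R,8aR)-5-hydroxy-1,8a-dimethyl-6-oxo-7-[(2Z)-1-oxopropan-2-ylidene]decahydronaphthalen-2-yl (2E,4E,6E)-5-methyldodeca-2,4,6-trienoate, via furan endoperoxide 26 (not isolated)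
Conditions: O2, tetraphenylporphyrin (1 mol %), visible light, CH2Cl2, −78 °C; then Me2S, −78 → 0 °C; used crude
Reagents that add atoms: oxygen, O=O
Why: [4+2] photooxygenation of the electron-rich trialkylfuran by singlet oxygen (expected to be much faster than attack on the ester-conjugated triene) and reduction of the endoperoxide release the C8 ketone and C12 aldehyde as a cis-enedione, so the Z geometry of C7=C11 is inherited from the furan ring, while Achmatowicz-type closure of the C9 hydroxyl onto C12 would need a bridgehead alkene.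

**Step 15**
Reactants: 27 (1R,2R,4aS,5R,8aR)-5-hydroxy-1,8a-dimethyl-6-oxo-7-[(2Z)-1-oxopropan-2-ylidene]decahydronaphthalen-2-yl (2E,4E,6E)-5-methyldodeca-2,4,6-trienoate
Product: 28 (1R,2R,4aS,5R,8aR)-5-hydroxy-7-[(2Z)-1-hydroxypropan-2-ylidene]-1,8a-dimethyl-6-oxodecahydronaphthalen-2-yl (2E,4E,6E)-5-methyldodeca-2,4,6-trienoate
Conditions: NaBH4 (0.5 equiv), MeOH/CH2Cl2 (1:4), −78 °C; pH 7 phosphate buffer
Reagents that add atoms: none
Why: chemoselective borohydride 1,2-reduction, since the aldehyde should react much faster than the hindered cross-conjugated C8 ketone or the ester, and neutral work-up avoids cyclodehydration of the hydroxy enone back to the furan.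

**Compound list**
1 | (R)-but-3-yn-2-ol | C#C[C@@H](C)O | starting material
2 | (R)-but-3-yn-2-yl methanesulfonate | C#C[C@@H](C)OS(C)(=O)=O | intermediate
3 | (P)-tributyl(buta-1,2-dien-1-yl)stannane (aS) | CCCC[Sn](CCCC)(CCCC)[CH]=[C@@]=[CH]C | intermediate
4 | pent-4-enal | C=CCCC=O | starting material
5 | (3R,4R)-3-methyloct-7-en-1-yn-4-ol | C#C[C@@H](C)[C@H](O)CCC=C | intermediate
6 | cyclic alkenylalane chelate (six-membered Al–O–C4–C3–C2=C1 ring, methyl on aluminium) | C[Al]1O[C@H](CCC=C)[C@H](C)C(C)=C1 | intermediate (not isolated)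
7 | (1Z,3R,4R)-1-iodo-2,3-dimethylocta-1,7-dien-4-ol | I/C=C(C)\[C@@H](C)[C@H](O)CCC=C | intermediate
8 | vinylboronic acid pinacol ester | C=CB1OC(C)(C)C(C)(C)O1 | starting material
9 | (1Z,3R,4R,7E)-1-iodo-2,3-dimethyl-8-(4,4,5,5-tetramethyl-1,3,2-dioxaborolan-2-yl)octa-1,7-dien-4-ol | I/C=C(C)\[C@@H](C)[C@H](O)CC/C=C/B1OC(C)(C)C(C)(C)O1 | intermediate
10 | 3,4-dibromofuran | Brc1cocc1Br | starting material
11 | (4-bromofuran-3-yl)lithium | [Li]c1cocc1Br | intermediate (not isolated)
12 | 3-bromo-4-methylfuran | Cc1cocc1Br | intermediate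
13 | (4-methylfuran-3-yl)lithium | [Li]c1cocc1C | intermediate (not isolated)
14 | (4-methylfuran-3-yl)zinc chloride | Cl[Zn]c1cocc1C | intermediate (not isolated)
15 | (1Z,3R,4R,7E)-2,3-dimethyl-1-(4-methylfuran-3-yl)-8-(4,4,5,5-tetramethyl-1,3,2-dioxaborolan-2-yl)octa-1,7-dien-4-ol | Cc1cocc1/C=C(C)\[C@@H](C)[C@H](O)CC/C=C/B1OC(C)(C)C(C)(C)O1 | intermediate
16 | dihydrobenzofuran cycloadduct: 4a,5,6,7,8,8a,9,9a-octahydro isomer of 17 with C2=C3 and C3a=C4 double bonds, ring oxygen on C9a cis to boron | O[C@@H]1CC[C@@H]2[C@@H](B3OC(C)(C)C(C)(C)O3)[C@H]3OC=C(C)C3=C[C@]2(C)[C@H]1C | intermediate (not isolated)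
17 | (4aS,5R,6R,8aR,9R)-3,4a,5-trimethyl-9-(4,4,5,5-tetramethyl-1,3,2-dioxaborolan-2-yl)-4,4a,5,6,7,8,8a,9-octahydronaphtho[2,3-b]furan-6-ol (cis-fused) | O[C@@H]1CC[C@@H]2[C@@H](B3OC(C)(C)C(C)(C)O3)c3occ(C)c3C[C@]2(C)[C@H]1C | intermediate
18 | (E)-oct-2-enal | CCCCC/C=C/C=O | starting material
19 | (E)-non-3-en-1-yne | CCCCC/C=C/C#C | intermediate
20 | [(1E,3E)-2-methylnona-1,3-dien-1-yl]dimethylalane | CCCCC/C=C/C(C)=C/[Al](C)C | intermediate (not isolated)
21 | (1E,3E)-1-iodo-2-methylnona-1,3-diene | CCCCC/C=C/C(C)=C/I | intermediate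
22 | acrylic acid | C=CC(=O)O | starting material
23 | (2E,4E,6E)-5-methyldodeca-2,4,6-trienoic acid | CCCCC/C=C/C(C)=C/C=C/C(=O)O | intermediate
24 | (4aS,5R,6R,8aR,9R)-3,4a,5-trimethyl-9-(4,4,5,5-tetramethyl-1,3,2-dioxaborolan-2-yl)-4,4a,5,6,7,8,8a,9-octahydronaphtho[2,3-b]furan-6-yl (2E,4E,6E)-5-methyldodeca-2,4,6-trienoate | CCCCC/C=C/C(C)=C/C=C/C(=O)O[C@@H]1CC[C@@H]2[C@@H](B3OC(C)(C)C(C)(C)O3)c3occ(C)c3C[C@]2(C)[C@H]1C | intermediate
25 | (4aR,5R,6R,8aS,9R)-9-hydroxy-3,4a,5-trimethyl-4,4a,5,6,7,8,8a,9-octahydronaphtho[2,3-b]furan-6-yl (2E,4E,6E)-5-methyldodeca-2,4,6-trienoate | CCCCC/C=C/C(C)=C/C=C/C(=O)O[C@@H]1CC[C@@H]2[C@@H](O)c3occ(C)c3C[C@]2(C)[C@H]1C | intermediate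
26 | furan endoperoxide of 25 (O–O bridge between C8 and C12; either face, new centres left open) | CCCCC/C=C/C(C)=C/C=C/C(=O)O[C@@H]1CC[C@@H]2[C@@H](O)C34OOC(O3)C(C)=C4C[C@]2(C)[C@H]1C | intermediate (not isolated)
27 | (1R,2R,4aS,5R,8aR)-5-hydroxy-1,8a-dimethyl-6-oxo-7-[(2Z)-1-oxopropan-2-ylidene]decahydronaphthalen-2-yl (2E,4E,6E)-5-methyldodeca-2,4,6-trienoate | CCCCC/C=C/C(C)=C/C=C/C(=O)O[C@@H]1CC[C@@H]2[C@@H](O)C(=O)/C(=C(/C)C=O)C[C@]2(C)[C@H]1C | intermediate
28 | (1R,2R,4aS,5R,8aR)-5-hydroxy-7-[(2Z)-1-hydroxypropan-2-ylidene]-1,8a-dimethyl-6-oxodecahydronaphthalen-2-yl (2E,4E,6E)-5-methyldodeca-2,4,6-trienoate | CCCCC/C=C/C(C)=C/C=C/C(=O)O[C@@H]1CC[C@@H]2[C@@H](O)C(=O)/C(=C(/C)CO)C[C@]2(C)[C@H]1C | target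

**Count**
Total steps: 15. Longest linear sequence: 11 steps (1, 2, 3, 4, 5, 7, 8, 12, 13, 14, 15).

**Steps most likely to fail**

Step 8. A weak dienophile has to break furan aromaticity at a hindered, fully substituted diene terminus, so the cycloaddition may stay slower than thermal degradation of the vinylfuran (polymerisation, or Z-to-E isomerisation of the diene before ring closure). The fallback sets out from 15 and comes back at 17, and replaces the thermal reaction of the boronic ester by the cycloaddition of a Lewis-acidic alkenyldihaloborane made in the flask. KHF2 in MeOH/H2O should convert 15 into the potassium trifluoroborate F1. Me3SiCl with 2,6-di-tert-butylpyridine in MeCN/CH2Cl2 (−20 → 23 °C) should silylate the hydroxyl and abstract fluoride to give the O-silylated alkenyldifluoroborane F2. This far stronger dienophile should cyclise near room temperature through the same transition state to the tricyclic difluoroborane F3. Pinacol and Et3N should then give the silyl ether boronate F4, and K2CO3 in MeOH removes the trimethylsilyl group to return 17.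

Step 14. Chemoselectivity may be lost through oxygenation of the triene, over-oxidation of the enedione, or participation of the free C9 hydroxyl. The fallback sets out from 25 and comes back at 28, and uses a protected substrate with a halonium-type oxidant instead of singlet oxygen. Et3SiOTf and 2,6-lutidine should give the triethylsilyl ether F5. NBS with NaHCO3 in acetone/H2O at −20 °C should open the furan hydrolytically to the silylated Z keto-aldehyde F6, the electron-poor trienoate being inert to the electrophilic bromine source. NaBH4 at −78 °C should reduce the aldehyde to the silylated hydroxy enone F7, and Bu4NF buffered with AcOH at 0 °C removes the silyl group to give 28.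

Step 4. The syn-to-anti isomerisation of the alkenylalane may stay incomplete, or the terminal alkene may be carbometalated during the prolonged heating. The fallback sets out from 5 (with 12 and 8) and comes back at 15, and builds the Z alkene by syn-carbozincation of an arylalkyne. Sonogashira coupling of 5 with 12 (Pd(PPh3)2Cl2, CuI, Et3N, 60 °C) should give the alkynylfuran F8. Syn-methylzincation with Me2Zn and Ni(acac)2 (20 mol %, THF/NMP, −35 → 0 °C) should deliver methyl to the alkyl-bearing alkyne carbon and zinc to the furyl-bearing one, and aq. NH4Cl then gives the Z dienol F9. Cross-metathesis of F9 with 8 (second-generation Grubbs catalyst) gives 15, the hindered trisubstituted alkene not being expected to take part.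

**Further compounds**
F1 | step 8 | potassium trifluoro[(1E,5R,6R,7Z)-5-hydroxy-6,7-dimethyl-8-(4-methylfuran-3-yl)octa-1,7-dien-1-yl]borate | Cc1cocc1/C=C(C)\[C@@H](C)[C@H](O)CC/C=C/[B-](F)(F)F.[K+]
F2 | step 8 | O-trimethylsilyl (E)-alkenyldifluoroborane derived from F1 | Cc1cocc1/C=C(C)\[C@@H](C)[C@H](O[Si](C)(C)C)CC/C=C/B(F)F
F3 | step 8 | tricyclic 9-difluoroboryl furan, 6-O-trimethylsilyl ether (ring stereochemistry as in 17) | C[Si](C)(C)O[C@@H]1CC[C@@H]2[C@@H](B(F)F)c3occ(C)c3C[C@]2(C)[C@H]1C
F4 | step 8 | 6-O-trimethylsilyl ether of 17 | C[Si](C)(C)O[C@@H]1CC[C@@H]2[C@@H](B3OC(C)(C)C(C)(C)O3)c3occ(C)c3C[C@]2(C)[C@H]1C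
F5 | step 14 | 9-O-triethylsilyl ether of 25 | CCCCC/C=C/C(C)=C/C=C/C(=O)O[C@@H]1CC[C@@H]2[C@@H](O[Si](CC)(CC)CC)c3occ(C)c3C[C@]2(C)[C@H]1C
F6 | step 14 | 9-O-triethylsilyl ether of 27 | CCCCC/C=C/C(C)=C/C=C/C(=O)O[C@@H]1CC[C@@H]2[C@@H](O[Si](CC)(CC)CC)C(=O)/C(=C(/C)C=O)C[C@]2(C)[C@H]1C
F7 | step 14 | 9-O-triethylsilyl ether of 28 | CCCCC/C=C/C(C)=C/C=C/C(=O)O[C@@H]1CC[C@@H]2[C@@H](O[Si](CC)(CC)CC)C(=O)/C(=C(/C)CO)C[C@]2(C)[C@H]1C
F8 | step 4 | (3R,4R)-3-methyl-1-(4-methylfuran-3-yl)oct-7-en-1-yn-4-ol | Cc1cocc1C#C[C@@H](C)[C@H](O)CCC=C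
F9 | step 4 | (1Z,3R,4R)-2,3-dimethyl-1-(4-methylfuran-3-yl)octa-1,7-dien-4-ol | Cc1cocc1/C=C(C)\[C@@H](C)[C@H](O)CCC=C
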